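Ring A is built last. Its six carbons are cut into a C5–C6–C7–C8 unit, a 4-benzyloxy-3-methoxycyclobutenone, and a C4a–C8a unit, a siloxyalkyne that already carries C4, C3, C2 and ring B with both stereocentres in place. One thermal benzannulation joins the fragments, closes ring A and delivers its four oxygens in four different states (free 5-OH, 6-OBn, 7-OMe, silyl ether on C8a, the later O1) with H on C8. The step exploits the hexasubstituted 5,6,7-trioxygenated ring A, whose pattern cannot be set cleanly on a preformed arene. Ring C is then closed through O1–C2 with inversion and C4 is oxidised.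

Key step: step 12

Remark: flavonoid numbering (O1, C2, C3, C4, C4a to C8a; rings A, B, C) is used for the open-chain intermediates as well. C2 is the benzylic carbon on ring B, C3 the methoxy-bearing carbon, C4 the next carbon. C4 is carried as a mixture of both epimers from compound 13 to compound 32 and is written without configuration.

**Route**

Step 1
Reactants: 1 2,3-dihydroxy-4-methoxybenzaldehyde
Product: 2 2,3-bis(benzyloxy)-4-methoxybenzaldehyde
Conditions: BnBr, K2CO3, DMF, 60 °C
Reagents that add atoms: benzyl bromide, BrCc1ccccc1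
Why: Williamson etherification of both phenols (carbonate deprotonation, SN2 on the benzylic bromide); the aldehyde is inert and the benzyl ethers are the only protecting groups that must last to the final step.

Step 2
Reactants: 3 (R)-4-benzyl-2-oxazolidinone; 4 methoxyacetyl chloride
Product: 6 (R)-4-benzyl-3-(methoxyacetyl)oxazolidin-2-one, via lithium oxazolidinide 5 (not isolated)
Conditions: n-BuLi, THF, −78 °C; then 4, −78 to 0 °C
Reagents that add atoms: none
Why: N-acylation of the lithiated Evans auxiliary by the acid chloride, a standard route to N-glycolyl oxazolidinones.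

Step 3
Reactants: 2 2,3-bis(benzyloxy)-4-methoxybenzaldehyde; 6 (R)-4-benzyl-3-(methoxyacetyl)oxazolidin-2-one
Product: 8 (R)-4-benzyl-3-[(2R,3S)-3-(2,3-bis(benzyloxy)-4-methoxyphenyl)-3-hydroxy-2-methoxypropanoyl]oxazolidin-2-one, via boron enolate 7 (not isolated)
Conditions: Bu2BOTf, Et3N, CH2Cl2, −78 to 0 °C; then 2, −78 to 0 °C; pH 7 buffer, MeOH, H2O2
Reagents that add atoms: none
Why: Evans syn glycolate aldol: the (Z)-boron enolate reacts through a closed chair transition state on the enolate face remote from the benzyl group of the auxiliary, which should set C3 (R) and the C2 carbinol (S) together as the syn pair.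

Step 4
Reactants: 8 syn aldol adduct
Product: 9 (2R,3S)-3-[2,3-bis(benzyloxy)-4-methoxyphenyl]-3-hydroxy-N,2-dimethoxy-N-methylpropanamide
Conditions: MeNHOMe·HCl, AlMe3, THF, −20 to 0 °C; aq. potassium sodium tartrate
Reagents that add atoms: N,O-dimethylhydroxylamine hydrochloride, CNOC.Cl
Why: Weinreb transamidation of the imide by the aluminium amide, directed to the exocyclic carbonyl by the free β-hydroxyl; the auxiliary is released for recovery and the α-centre is not enolised.

Step 5
Reactants: 9 Weinreb amide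
Product: 10 (2R,3S)-3-[2,3-bis(benzyloxy)-4-methoxyphenyl]-N,2-dimethoxy-N-methyl-3-(triethylsilyloxy)propanamide
Conditions: TESOTf, 2,6-lutidine, CH2Cl2, −78 to 0 °C
Reagents that add atoms: triethylsilyl triflate, CC[Si](CC)(CC)OS(=O)(=O)C(F)(F)F
Why: O-silylation of the hindered benzylic carbinol with the silyl triflate; triethylsilyl is chosen so that this ether can later be removed beside a tert-butyldimethylsilyl ether.

Step 6
Reactants: 10 silylated Weinreb amide
Product: 11 (2R,3S)-3-[2,3-bis(benzyloxy)-4-methoxyphenyl]-2-methoxy-3-(triethylsilyloxy)propanal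
Conditions: diisobutylaluminium hydride, THF, −78 °C; aq. potassium sodium tartrate
Reagents that add atoms: none
Why: partial reduction of a Weinreb amide, which accepts only one hydride before work-up and so stops at the aldehyde; the cold, non-basic conditions should keep the α-methoxy centre intact.

Step 7
Reactants: 11 aldehyde; 12 ethynylmagnesium bromide
Product: 13 5-[2,3-bis(benzyloxy)-4-methoxyphenyl]-4-methoxy-5-(triethylsilyloxy)pent-1-yn-3-ol (C2 and C3 unchanged in space from 8; C4 carbinol as both epimers)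
Conditions: THF, −78 to 0 °C; aq. NH4Cl
Reagents that add atoms: none
Why: Grignard 1,2-addition of the acetylide to the aldehyde brings in C4a and C8a; the new C4 centre needs no control because it is oxidised to the ketone in step 17.

Step 8
Reactants: 13 propargylic alcohol
Product: 14 5-[2,3-bis(benzyloxy)-4-methoxyphenyl]-3-(tert-butyldimethylsilyloxy)-4-methoxy-5-(triethylsilyloxy)pent-1-yne (C2 and C3 as in 8; C4 both epimers)
Conditions: TBSOTf, 2,6-lutidine, CH2Cl2, −78 to 0 °C
Reagents that add atoms: tert-butyldimethylsilyl triflate, CC(C)(C)[Si](C)(C)OS(=O)(=O)C(F)(F)F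
Why: O-silylation of the secondary propargylic alcohol; this more robust silyl ether masks C4 until after ring C is closed.

Step 9
Reactants: 14 terminal alkyne
Product: 17 1-(triisopropylsilyloxy)alkyne of 14 (C≡C–OTIPS; 4-OTBS; 3-OMe; 2-OTES; ring B unchanged), via lithium acetylide 15 (not isolated), via lithium ynolate 16 (not isolated)
Conditions: n-BuLi, THF, −78 °C; t-BuOOLi (from t-BuOOH and LiN(SiMe3)2), −78 to 0 °C; TIPSOTf, −78 to 0 °C
Reagents that add atoms: tert-butyl hydroperoxide, CC(C)(C)OO; triisopropylsilyl triflate, CC(C)[Si](C(C)C)(C(C)C)OS(=O)(=O)C(F)(F)F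
Why: Julia oxidation of a lithium acetylide by lithium tert-butyl peroxide (electrophilic oxygen transfer with loss of tert-butoxide) gives the ynolate, which the bulky silyl triflate traps on oxygen; the silyl and benzyl ethers are inert to these cold, aprotic conditions.

Step 10
Reactants: 18 chloroacetaldehyde dimethyl acetal
Product: 20 methoxyacetylene, via sodium methoxyacetylide 19 (not isolated)
Conditions: NaNH2, liq. NH3, −33 °C; aq. NH4Cl, distil
Reagents that add atoms: none
Why: twofold base-induced elimination (hydrogen chloride, then methanol) from the chloroacetal, a standard preparation of this volatile ynol ether, which is used at once.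

Step 11
Reactants: 20 methoxyacetylene; 21 benzyloxyacetyl chloride
Product: 23 4-(benzyloxy)-3-methoxycyclobut-2-en-1-one (racemic), via benzyloxyketene 22 (not isolated)
Conditions: 20 (excess), Et3N (slow addition), Et2O, 0 °C to rt
Reagents that add atoms: none
Why: dehydrochlorination of the acid chloride releases the ketene, which undergoes thermal [2+2] cycloaddition with the ynol ether; the nucleophilic terminal alkyne carbon bonds to the ketene carbonyl carbon, which places methoxy on C3 and benzyloxy on C4 of the cyclobutenone.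

Step 12
Reactants: 17 siloxyalkyne; 23 4-(benzyloxy)-3-methoxycyclobut-2-en-1-one
Product: 28 6-(benzyloxy)-2-[3-(2,3-bis(benzyloxy)-4-methoxyphenyl)-1-(tert-butyldimethylsilyloxy)-2-methoxy-3-(triethylsilyloxy)propyl]-5-methoxy-3-(triisopropylsilyloxy)phenol (ring A with free 5-OH; C2 and C3 as in 8; C4 both epimers), via vinylketene 24 (not isolated), via vinylcyclobutenone 25 (not isolated), via dienylketene 26 (not isolated), via cyclohexadienone 27 (not isolated)
Conditions: toluene, 80 to 110 °C, 23 (1.3 equiv) added slowly to 17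
Reagents that add atoms: none
Why: Heating opens 23 by 4π conrotatory electrocyclic cleavage (benzyloxy rotating outward) to vinylketene 24, whose ketene carbon (C5) is attacked by the oxygen-remote, nucleophilic alkyne carbon of 17 (C4a) in a regiospecific [2+2] cycloaddition that also forms C8–C8a and gives 25. A second 4π opening of 25 breaks C5–C8 to dienylketene 26, and ring A closes by 6π disrotatory electrocyclisation (re-forming C5–C6) to dienone 27, which tautomerises to phenol 28. This is the Danheiser benzannulation in its siloxyalkyne version, known to give resorcinol monosilyl ethers. No stereocentre is created: the racemic centre of 23 is lost on aromatisation, and C2 and C3 sit as silyl ether and methyl ether in a neutral medium and are not touched. The only selectivity needed is the regiochemistry of the ketene–alkyne [2+2], which the polarisation of the siloxyalkyne fixes, so that the chain lies between the new free 5-OH and the silyl ether on C8a. Slow addition of 23 keeps the vinylketene concentration low and limits its dimerisation and the acylation of 28.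

Step 13
Reactants: 28 ring A phenol
Product: 29 5-O-benzyl ether of 28 (ring A: 5-OBn; 6-OBn; 7-OMe; 8a-OTIPS; chain: 4-OTBS; 3-OMe; 2-OTES)
Conditions: BnBr, K2CO3, Bu4NI (cat.), acetone, 50 °C
Reagents that add atoms: benzyl bromide, BrCc1ccccc1
Why: Williamson etherification of the only free phenol; anhydrous carbonate in acetone should leave the aryl triisopropylsilyl ether and both alkyl silyl ethers in place, which preserves the distinction between O5 and the later O1.

Step 14
Reactants: 29 fully protected benzannulation product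
Product: 30 phenol–alcohol (8a-OH and C2-OH free; 4-OTBS; 5-OBn; 6-OBn; 7-OMe; ring B benzyl ethers kept)
Conditions: Bu4NF, AcOH, THF, 0 °C to rt
Reagents that add atoms: none
Why: fluoride-induced desilylation under acetic acid buffering: the aryl silyl ether and the triethylsilyl ether are cleaved far faster than the hindered secondary tert-butyldimethylsilyl ether on C4, and the buffer suppresses base-mediated silyl migration from O4 to O2.

Step 15
Reactants: 30 phenol–alcohol
Product: 31 2,3-trans-5,6-bis(benzyloxy)-2-[2,3-bis(benzyloxy)-4-methoxyphenyl]-4-(tert-butyldimethylsilyloxy)-3,7-dimethoxyflavan (chroman; C2 and C3 as in the target; C4 both epimers)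
Conditions: PPh3, DIAD, THF, 0 °C to rt
Reagents that add atoms: none
Why: intramolecular Mitsunobu etherification: the phenol on C8a displaces the activated C2 carbinol in a 6-exo-tet SN2 closure of ring C with inversion at C2, which turns the syn aldol pattern into the 2,3-trans arrangement (C2 R) that is also the thermodynamically preferred one; C3 is untouched.

Step 16
Reactants: 31 flavan silyl ether
Product: 32 2,3-trans-5,6-bis(benzyloxy)-2-[2,3-bis(benzyloxy)-4-methoxyphenyl]-3,7-dimethoxyflavan-4-ol (C4 both epimers)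
Conditions: Bu4NF, THF, rt to 45 °C
Reagents that add atoms: none
Why: fluoride cleavage of the hindered secondary silyl ether; the substrate now carries only ether functions and tolerates the basic fluoride source.

Step 17
Reactants: 32 flavan-4-ol
Product: 33 (2R,3R)-5,6-bis(benzyloxy)-2-[2,3-bis(benzyloxy)-4-methoxyphenyl]-3,7-dimethoxychroman-4-one
Conditions: Dess–Martin periodinane, NaHCO3, CH2Cl2, 0 °C to rt
Reagents that add atoms: none
Why: Dess–Martin oxidation of the benzylic secondary alcohol, in which both C4 epimers converge on one ketone; the buffered, non-basic medium should avoid epimerisation at C3 and retro-oxa-Michael opening of ring C.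

Step 18
Reactants: 33 tetrabenzyl flavanone
Product: 34 (2R,3R)-2-(2,3-dihydroxy-4-methoxyphenyl)-5,6-dihydroxy-3,7-dimethoxychroman-4-one (target)
Conditions: H2 (1 atm), 10% Pd/C, EtOAc–MeOH, rt
Reagents that add atoms: none
Why: hydrogenolysis of the four aryl benzyl ethers over palladium on carbon under neutral conditions; the aryl ketone and both stereocentres should be left intact, giving the target as the (2R,3R) enantiomer, which is handled under inert gas because of its catechol units.

**Compound list**

1 | 2,3-dihydroxy-4-methoxybenzaldehyde | COc1ccc(C=O)c(O)c1O | starting material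
2 | 2,3-bis(benzyloxy)-4-methoxybenzaldehyde | COc1ccc(C=O)c(OCc2ccccc2)c1OCc1ccccc1 | intermediate
3 | (R)-4-benzyl-2-oxazolidinone | O=C1OC[C@@H](Cc2ccccc2)N1 | starting material
4 | methoxyacetyl chloride | COCC(Cl)=O | starting material
5 | N-lithio derivative of 3 (formed in the flask) | O=C1OC[C@@H](Cc2ccccc2)N1[Li] | intermediate
6 | (R)-4-benzyl-3-(methoxyacetyl)oxazolidin-2-one | COCC(=O)N1[C@H](Cc2ccccc2)COC1=O | intermediate
7 | (Z)-dibutylboron enolate of 6 (formed in the flask) | CO/C=C(\OB(CCCC)CCCC)N1[C@H](Cc2ccccc2)COC1=O | intermediate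
8 | (R)-4-benzyl-3-[(2R,3S)-3-(2,3-bis(benzyloxy)-4-methoxyphenyl)-3-hydroxy-2-methoxypropanoyl]oxazolidin-2-one | COc1ccc([C@H](O)[C@@H](OC)C(=O)N2[C@H](Cc3ccccc3)COC2=O)c(OCc2ccccc2)c1OCc1ccccc1 | intermediate
9 | (2R,3S)-3-[2,3-bis(benzyloxy)-4-methoxyphenyl]-3-hydroxy-N,2-dimethoxy-N-methylpropanamide | COc1ccc([C@H](O)[C@@H](OC)C(=O)N(C)OC)c(OCc2ccccc2)c1OCc1ccccc1 | intermediate
10 | (2R,3S)-3-[2,3-bis(benzyloxy)-4-methoxyphenyl]-N,2-dimethoxy-N-methyl-3-(triethylsilyloxy)propanamide | COc1ccc([C@H](O[Si](CC)(CC)CC)[C@@H](OC)C(=O)N(C)OC)c(OCc2ccccc2)c1OCc1ccccc1 | intermediate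
11 | (2R,3S)-3-[2,3-bis(benzyloxy)-4-methoxyphenyl]-2-methoxy-3-(triethylsilyloxy)propanal | COc1ccc([C@H](O[Si](CC)(CC)CC)[C@@H](OC)C=O)c(OCc2ccccc2)c1OCc1ccccc1 | intermediate
12 | ethynylmagnesium bromide | C#C[Mg]Br | starting material
13 | 5-[2,3-bis(benzyloxy)-4-methoxyphenyl]-4-methoxy-5-(triethylsilyloxy)pent-1-yn-3-ol (C2, C3 as in 8; C4 epimers) | COc1ccc([C@H](O[Si](CC)(CC)CC)[C@@H](OC)C(O)C#C)c(OCc2ccccc2)c1OCc1ccccc1 | intermediate
14 | 5-[2,3-bis(benzyloxy)-4-methoxyphenyl]-3-(tert-butyldimethylsilyloxy)-4-methoxy-5-(triethylsilyloxy)pent-1-yne (C2, C3 as in 8; C4 epimers) | COc1ccc([C@H](O[Si](CC)(CC)CC)[C@@H](OC)C(O[Si](C)(C)C(C)(C)C)C#C)c(OCc2ccccc2)c1OCc1ccccc1 | intermediate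
15 | lithium acetylide of 14 (formed in the flask) | COc1ccc([C@H](O[Si](CC)(CC)CC)[C@@H](OC)C(O[Si](C)(C)C(C)(C)C)C#C[Li])c(OCc2ccccc2)c1OCc1ccccc1 | intermediate
16 | lithium ynolate derived from 15 (formed in the flask) | COc1ccc([C@H](O[Si](CC)(CC)CC)[C@@H](OC)C(O[Si](C)(C)C(C)(C)C)C#CO[Li])c(OCc2ccccc2)c1OCc1ccccc1 | intermediate
17 | 5-[2,3-bis(benzyloxy)-4-methoxyphenyl]-3-(tert-butyldimethylsilyloxy)-4-methoxy-5-(triethylsilyloxy)-1-(triisopropylsilyloxy)pent-1-yne (C2, C3 as in 8; C4 epimers) | COc1ccc([C@H](O[Si](CC)(CC)CC)[C@@H](OC)C(O[Si](C)(C)C(C)(C)C)C#CO[Si](C(C)C)(C(C)C)C(C)C)c(OCc2ccccc2)c1OCc1ccccc1 | intermediate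
18 | chloroacetaldehyde dimethyl acetal | COC(OC)CCl | starting material
19 | sodium methoxyacetylide (formed in the flask) | COC#C[Na] | intermediate
20 | methoxyacetylene | COC#C | intermediate
21 | benzyloxyacetyl chloride | O=C(Cl)COCc1ccccc1 | starting material
22 | benzyloxyketene (formed in the flask) | O=C=COCc1ccccc1 | intermediate
23 | 4-(benzyloxy)-3-methoxycyclobut-2-en-1-one (racemic) | O=C1C=C(OC)C1OCc1ccccc1 | intermediate
24 | (Z)-4-(benzyloxy)-3-methoxybuta-1,3-dien-1-one, the vinylketene (formed in the flask) | O=C=C/C(OC)=C/OCc1ccccc1 | intermediate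
25 | 4-vinylcyclobutenone from 24 and 17: 4-[(Z)-2-(benzyloxy)-1-methoxyvinyl]-3-(triisopropylsilyloxy)cyclobut-2-en-1-one carrying the C4–C3–C2–ring B chain on C2 of the four-membered ring (formed in the flask) | CO/C(=C\OCc1ccccc1)C1C(=O)C(C(O[Si](C)(C)C(C)(C)C)[C@H](OC)[C@@H](O[Si](CC)(CC)CC)c2ccc(OC)c(OCc3ccccc3)c2OCc2ccccc2)=C1O[Si](C(C)C)(C(C)C)C(C)C | intermediate
26 | dienylketene from ring opening of 25 (formed in the flask) | O=C=C(C(O[Si](C)(C)C(C)(C)C)[C@H](OC)[C@@H](O[Si](CC)(CC)CC)c1ccc(OC)c(OCc2ccccc2)c1OCc1ccccc1)/C(O[Si](C(C)C)(C(C)C)C(C)C)=C\C(OC)=C\OCc1ccccc1 | intermediate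
27 | 6-(benzyloxy)-5-methoxy-3-(triisopropylsilyloxy)cyclohexa-2,4-dien-1-one carrying the chain on C2, the keto tautomer of 28 (formed in the flask) | O=C1C(C(O[Si](C)(C)C(C)(C)C)[C@H](OC)[C@@H](O[Si](CC)(CC)CC)c2ccc(OC)c(OCc3ccccc3)c2OCc2ccccc2)=C(O[Si](C(C)C)(C(C)C)C(C)C)C=C(OC)C1OCc1ccccc1 | intermediate
28 | 6-(benzyloxy)-2-[3-(2,3-bis(benzyloxy)-4-methoxyphenyl)-1-(tert-butyldimethylsilyloxy)-2-methoxy-3-(triethylsilyloxy)propyl]-5-methoxy-3-(triisopropylsilyloxy)phenol (C2, C3 as in 8; C4 epimers) | COc1cc(O[Si](C(C)C)(C(C)C)C(C)C)c(C(O[Si](C)(C)C(C)(C)C)[C@H](OC)[C@@H](O[Si](CC)(CC)CC)c2ccc(OC)c(OCc3ccccc3)c2OCc2ccccc2)c(O)c1OCc1ccccc1 | intermediate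
29 | 5-O-benzyl ether of 28 | COc1cc(O[Si](C(C)C)(C(C)C)C(C)C)c(C(O[Si](C)(C)C(C)(C)C)[C@H](OC)[C@@H](O[Si](CC)(CC)CC)c2ccc(OC)c(OCc3ccccc3)c2OCc2ccccc2)c(OCc2ccccc2)c1OCc1ccccc1 | intermediate
30 | phenol–alcohol from 29 (8a-OH and C2-OH free, 4-OTBS kept) | COc1cc(O)c(C(O[Si](C)(C)C(C)(C)C)[C@H](OC)[C@@H](O)c2ccc(OC)c(OCc3ccccc3)c2OCc2ccccc2)c(OCc2ccccc2)c1OCc1ccccc1 | intermediate
31 | 2,3-trans-5,6-bis(benzyloxy)-2-[2,3-bis(benzyloxy)-4-methoxyphenyl]-4-(tert-butyldimethylsilyloxy)-3,7-dimethoxyflavan (C2, C3 as in the target; C4 epimers) | COc1ccc([C@H]2Oc3cc(OC)c(OCc4ccccc4)c(OCc4ccccc4)c3C(O[Si](C)(C)C(C)(C)C)[C@@H]2OC)c(OCc2ccccc2)c1OCc1ccccc1 | intermediate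
32 | 2,3-trans-5,6-bis(benzyloxy)-2-[2,3-bis(benzyloxy)-4-methoxyphenyl]-3,7-dimethoxyflavan-4-ol (C2, C3 as in the target; C4 epimers) | COc1ccc([C@H]2Oc3cc(OC)c(OCc4ccccc4)c(OCc4ccccc4)c3C(O)[C@@H]2OC)c(OCc2ccccc2)c1OCc1ccccc1 | intermediate
33 | (2R,3R)-5,6-bis(benzyloxy)-2-[2,3-bis(benzyloxy)-4-methoxyphenyl]-3,7-dimethoxychroman-4-one | COc1ccc([C@H]2Oc3cc(OC)c(OCc4ccccc4)c(OCc4ccccc4)c3C(=O)[C@@H]2OC)c(OCc2ccccc2)c1OCc1ccccc1 | intermediate
34 | (2R,3R)-2-(2,3-dihydroxy-4-methoxyphenyl)-5,6-dihydroxy-3,7-dimethoxychroman-4-one | COc1ccc([C@H]2Oc3cc(OC)c(O)c(O)c3C(=O)[C@@H]2OC)c(O)c1O | target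

**Summary**

Total step count: 18. Longest linear sequence: 15 steps (steps 1, 3 to 9 and 12 to 18, from aldehyde 1).

**Steps most likely to fail**

1. Step 12 (benzannulation). The α-branched siloxyalkyne may intercept the vinylketene too slowly, so that the ketene dimerises or acylates the product phenol. Alternatively, the temperature needed to open 23 may let 17 rearrange to a silylketene by silyl shift. Fallback: the same vinylketene 24 is generated at room temperature by photochemical Wolff rearrangement of a diazo ketone (the diazo ketone version of this benzannulation) instead of by thermal ring opening. The fallback sets out from siloxyalkyne 17 and comes back at phenol 28. Commercial methyl methoxyacetate is formylated (methyl formate, NaH, THF) and the enolate O-benzylated (BnBr, DMF) to methyl (Z)-3-(benzyloxy)-2-methoxyacrylate F1. Saponification (LiOH, THF–H2O) gives (Z)-3-(benzyloxy)-2-methoxyacrylic acid F2, oxalyl chloride gives (Z)-3-(benzyloxy)-2-methoxyacryloyl chloride F3, and trimethylsilyldiazomethane with Et3N gives (Z)-4-(benzyloxy)-1-diazo-3-methoxybut-3-en-2-one F4. Irradiation of F4 with 17 in 1,2-dichloroethane at room temperature, then warming to 80 °C to complete the electrocyclic steps through 25, 26 and 27, should give 28.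

2. Step 9 (siloxyalkyne formation). Oxygen transfer from the peroxide to the hindered, highly functionalised acetylide may be incomplete or unselective, leaving alkyne or over-oxidised material. Fallback: the oxygen is introduced through an alkynyl ester. The fallback sets out from alkyne 14 and comes back at siloxyalkyne 17. Acetylide 15 (n-BuLi, THF, −78 °C) is treated with [bis(benzoyloxy)iodo]benzene to give the alkynyl benzoate of 14 F5. Two equivalents of MeLi in THF at −78 °C cleave the ester to ynolate 16, which is silylated with TIPSOTf as in the main route.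

3. Step 15 (Mitsunobu closure of ring C). Activation of the hindered benzylic carbinol may be slow, so that elimination towards the enol ether, or ionisation at the electron-rich benzylic carbon with loss of clean inversion, competes with ring closure. Fallback: ring closure by fluoride-triggered sulfonate displacement in place of redox condensation. The fallback sets out from 29 and comes back at flavan 31, bypassing 30. HF·pyridine in THF–pyridine at 0 °C removes only the triethylsilyl group to give the C2 alcohol with the aryl triisopropylsilyl ether retained F6. Methanesulfonic anhydride and Et3N in CH2Cl2 at −40 °C give the C2 mesylate F7. Bu4NF added at −40 °C then frees the phenoxide on C8a, which displaces the mesylate with inversion (6-exo-tet) to give 31.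

**Further compounds**

F1 | step 12 | methyl (Z)-3-(benzyloxy)-2-methoxyacrylate | COC(=O)/C(OC)=C/OCc1ccccc1
F2 | step 12 | (Z)-3-(benzyloxy)-2-methoxyacrylic acid | OC(=O)/C(OC)=C/OCc1ccccc1
F3 | step 12 | (Z)-3-(benzyloxy)-2-methoxyacryloyl chloride | ClC(=O)/C(OC)=C/OCc1ccccc1
F4 | step 12 | (Z)-4-(benzyloxy)-1-diazo-3-methoxybut-3-en-2-one | [N-]=[N+]=CC(=O)/C(OC)=C/OCc1ccccc1
F5 | step 9 | alkynyl benzoate of 14: 5-[2,3-bis(benzyloxy)-4-methoxyphenyl]-3-(tert-butyldimethylsilyloxy)-4-methoxy-5-(triethylsilyloxy)pent-1-yn-1-yl benzoate | COc1ccc([C@H](O[Si](CC)(CC)CC)[C@@H](OC)C(O[Si](C)(C)C(C)(C)C)C#COC(=O)c2ccccc2)c(OCc2ccccc2)c1OCc1ccccc1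
F6 | step 15 | C2 alcohol from 29 (2-OH free; 8a-OTIPS and 4-OTBS kept) | COc1cc(O[Si](C(C)C)(C(C)C)C(C)C)c(C(O[Si](C)(C)C(C)(C)C)[C@H](OC)[C@@H](O)c2ccc(OC)c(OCc3ccccc3)c2OCc2ccccc2)c(OCc2ccccc2)c1OCc1ccccc1
F7 | step 15 | C2 methanesulfonate of F6 | COc1cc(O[Si](C(C)C)(C(C)C)C(C)C)c(C(O[Si](C)(C)C(C)(C)C)[C@H](OC)[C@@H](OS(C)(=O)=O)c2ccc(OC)c(OCc3ccccc3)c2OCc2ccccc2)c(OCc2ccccc2)c1OCc1ccccc1
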